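**Retrosynthetic overview** (prostanoid numbering: C9 ketone, C8 bears OAc, C12 bears the octenyl chain, C1–C7 is the ester chain)
1. Clavubicyclone 20 ⇒ Cope rearrangement (forms C5–C10, opens C7–C12) of the cis-divinylcyclopropane 19, a 1-acetoxy-6-endo-alkenylbicyclo[3.1.0]hex-3-en-2-one.
2. 19 ⇒ C7–C12 closure (Pd-allyl plus vinylogous C12 enolate, 3-exo) in the clavulone-type cyclopentenone 18, which already carries C8–OAc, both chains and all esters; closure and Cope run in one flask.
3. 18 ⇒ aldol (C7–C8) between α′-acetoxy enone 8 and γ-acetoxy enal 15; this sets quaternary C8 anti to the C12 chain.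
4. 8 ⇐ (R)-4-silyloxycyclopentenone 1 (allyl transfer/elimination, Z-selective cross-metathesis, α′-acetoxylation); 15 ⇐ methyl 4-oxobutanoate + 3,3-diethoxypropyne (asymmetric alkenylation sets C4).
5. Ring order: cyclopentenone (purchased) → cyclopropane C7–C8–C12 → six- and seven-membered rings of the bicyclo[3.2.1]octadienone in the Cope step.

Assumption: the presumed biogenesis is taken as clavulone-type cyclopentenone → C7–C12 closure to a 7,8,12-cyclopropane (cis-divinylcyclopropane) → Cope rearrangement.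

**Step 1**
Reactants: 1 (R)-4-[(tert-butyldimethylsilyl)oxy]cyclopent-2-en-1-one; 2 allylmagnesium bromide
Product: 5 (R)-4-allylcyclopent-2-en-1-one, via silyl enol ether 3 (not isolated), via silyloxy ketone 4 (not isolated)
Conditions: CuBr·SMe2 (1 equiv), TMSCl, THF, −78 °C; 1 M HCl; then DBU, CH2Cl2, 0 °C
Reagents that add atoms: none
Why: TMSCl-assisted conjugate addition of the allylcopper reagent occurs anti to the 4-silyloxy group, and E1cB β-elimination of silanolate then moves the enone, so the OTBS stereocentre is exchanged for C12 (R).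

**Step 2**
Reactants: 5 (R)-4-allylcyclopent-2-en-1-one; 6 hept-1-ene
Product: 7 (R)-4-[(2Z)-oct-2-en-1-yl]cyclopent-2-en-1-one
Conditions: 6 (8 equiv), Z-selective cyclometalated Ru–NHC nitrate metathesis catalyst (5 mol%), THF, 35 °C
Reagents that add atoms: none
Why: Z-selective olefin cross-metathesis of two unhindered terminal alkenes sets the 14Z alkene under catalyst control, while the electron-poor ring alkene does not react and C12 is untouched.

**Step 3**
Reactants: 7 (R)-4-[(2Z)-oct-2-en-1-yl]cyclopent-2-en-1-one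
Product: 8 (1R,5S)-5-[(2Z)-oct-2-en-1-yl]-2-oxocyclopent-3-en-1-yl acetate
Conditions: Mn(OAc)3·2H2O (3 equiv), benzene, reflux (Dean–Stark)
Reagents that add atoms: manganese(III) acetate, [Mn+3].CC([O-])=O.CC([O-])=O.CC([O-])=O
Why: Mn(OAc)3 α′-acetoxylation of enones is specific for the α′ carbon (C8) and gives mainly the 4,5-trans acetate; the C8 centre is re-enolised in step 6, so only C12 has to survive.

**Step 4**
Reactants: 9 3,3-diethoxyprop-1-yne; 10 methyl 4-oxobutanoate
Product: 14 methyl (4R,5E)-4-acetoxy-7,7-diethoxyhept-5-enoate, via alkenylborane 11 (not isolated), via alkenylzinc 12 (not isolated), via zinc alkoxide 13 (not isolated)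
Conditions: Cy2BH, toluene, 0 °C → rt; Me2Zn, −78 °C; (−)-MIB (5 mol%), 10, −30 → −10 °C; then Ac2O, −10 °C → rt
Reagents that add atoms: acetic anhydride, CC(=O)OC(C)=O
Why: Oppolzer–Walsh sequence (syn hydroboration, B→Zn transmetalation, amino-alcohol-catalysed alkenylzinc addition) gives the E-allylic alkoxide by Si-face delivery (4R), and acetylating the zinc alkoxide in situ prevents γ-lactonisation.

**Step 5**
Reactants: 14 methyl (4R,5E)-4-acetoxy-7,7-diethoxyhept-5-enoate
Product: 15 methyl (4R,5E)-4-acetoxy-7-oxohept-5-enoate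
Conditions: PPTS (cat.), acetone/H2O, rt
Reagents that add atoms: water, O
Why: Mild acid-catalysed acetal hydrolysis frees the E-enal without touching the acetate, the methyl ester or C4.

**Step 6**
Reactants: 8 (1R,5S)-5-[(2Z)-oct-2-en-1-yl]-2-oxocyclopent-3-en-1-yl acetate; 15 methyl (4R,5E)-4-acetoxy-7-oxohept-5-enoate
Product: 18 methyl (4R,5E,7S)-4-acetoxy-7-[(1R,5S)-1-acetoxy-5-[(2Z)-oct-2-en-1-yl]-2-oxocyclopent-3-en-1-yl]-7-[(tert-butoxycarbonyl)oxy]hept-5-enoate, via lithium enolate 16 (not isolated), via lithium aldolate 17 (not isolated)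
Conditions: LiHMDS (1.05 equiv), THF, −78 °C; 15, −78 °C, 15 min; then Boc2O, −78 → −30 °C
Reagents that add atoms: di-tert-butyl dicarbonate, CC(C)(C)OC(=O)OC(=O)OC(C)(C)C
Why: Kinetic deprotonation at the acetoxy-bearing C8 and a Zimmerman–Traxler aldol 1,2-addition to the enal on the face anti to the C12 chain set quaternary C8 (OAc cis to the chain), the ring-locked E-enolate should give the 7,8-anti (7S) aldolate, and in-situ carbonate formation precedes acetyl migration or retro-aldol; C7 is only a temporary stereocentre and its minor epimer is removed by chromatography.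

**Step 7**
Reactants: 18 methyl (4R,5E,7S)-4-acetoxy-7-[(1R,5S)-1-acetoxy-5-[(2Z)-oct-2-en-1-yl]-2-oxocyclopent-3-en-1-yl]-7-[(tert-butoxycarbonyl)oxy]hept-5-enoate
Product: 20 clavubicyclone, via divinylcyclopropane 19 (not isolated)
Conditions: Pd2(dba)3·CHCl3 (2.5 mol%), dppe (6 mol%), THF, 0 °C → rt (40 °C if the Cope step is slow)
Reagents that add atoms: none
Why: Proposed new method: Pd(0) ionises the allylic carbonate (Tsuji–Trost), the released tert-butoxide removes the vinylogous γ-H at C12 only once the π-allyl is in place, and the dienolate γ-carbon closes 3-exo on the proximal allyl terminus C7 anti to Pd (net retention at C7, which puts the E-alkenyl group endo and Pd on the outer face) to give 19, whose cis-divinylcyclopropane Cope rearrangement through the boat transition state forms C5–C10, places the E-alkene substituent endo (5R) and fixes C10 (R) from C8 (S); the closest known types are the Pd-catalysed vinylcyclopropanation of malonate-tethered allylic carbonates and the near-room-temperature Cope rearrangement of 6-endo-vinylbicyclo[3.1.0]hex-2-enes.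

**Compound list**
1 | (R)-4-[(tert-butyldimethylsilyl)oxy]cyclopent-2-en-1-one | O=C1C=C[C@H](O[Si](C)(C)C(C)(C)C)C1 | starting material
2 | allylmagnesium bromide | C=CC[Mg]Br | starting material
3 | tert-butyldimethyl{[(1R,2R)-2-allyl-4-(trimethylsilyloxy)cyclopent-3-en-1-yl]oxy}silane (silyl enol ether) | C[Si](C)(C)OC1=C[C@@H](CC=C)[C@H](O[Si](C)(C)C(C)(C)C)C1 | intermediate
4 | (3R,4R)-3-allyl-4-[(tert-butyldimethylsilyl)oxy]cyclopentan-1-one (3,4-trans) | O=C1C[C@@H](CC=C)[C@H](O[Si](C)(C)C(C)(C)C)C1 | intermediate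
5 | (R)-4-allylcyclopent-2-en-1-one | O=C1C=C[C@H](CC=C)C1 | intermediate
6 | hept-1-ene | C=CCCCCC | starting material
7 | (R)-4-[(2Z)-oct-2-en-1-yl]cyclopent-2-en-1-one | O=C1C=C[C@H](C/C=C\CCCCC)C1 | intermediate
8 | (1R,5S)-5-[(2Z)-oct-2-en-1-yl]-2-oxocyclopent-3-en-1-yl acetate (trans) | O=C1C=C[C@H](C/C=C\CCCCC)[C@H]1OC(C)=O | intermediate
9 | 3,3-diethoxyprop-1-yne | C#CC(OCC)OCC | starting material
10 | methyl 4-oxobutanoate | COC(=O)CCC=O | starting material
11 | dicyclohexyl[(1E)-3,3-diethoxyprop-1-en-1-yl]borane | CCOC(OCC)/C=C/B(C1CCCCC1)C1CCCCC1 | intermediate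
12 | [(1E)-3,3-diethoxyprop-1-en-1-yl](methyl)zinc | CCOC(OCC)/C=C/[Zn]C | intermediate
13 | methylzinc alkoxide of methyl (4R,5E)-7,7-diethoxy-4-hydroxyhept-5-enoate | CCOC(OCC)/C=C/[C@H](O[Zn]C)CCC(=O)OC | intermediate
14 | methyl (4R,5E)-4-acetoxy-7,7-diethoxyhept-5-enoate | CCOC(OCC)/C=C/[C@H](OC(C)=O)CCC(=O)OC | intermediate
15 | methyl (4R,5E)-4-acetoxy-7-oxohept-5-enoate | O=C/C=C/[C@H](OC(C)=O)CCC(=O)OC | intermediate
16 | lithium (3S)-2-acetoxy-3-[(2Z)-oct-2-en-1-yl]cyclopenta-1,4-dien-1-olate | [Li]OC1=C(OC(C)=O)[C@@H](C/C=C\CCCCC)C=C1 | intermediate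
17 | lithium (7S)-alkoxide of the aldol adduct (18 with OLi in place of OBoc) | O=C1C=C[C@H](C/C=C\CCCCC)[C@@]1(OC(C)=O)[C@@H](O[Li])/C=C/[C@H](OC(C)=O)CCC(=O)OC | intermediate
18 | methyl (4R,5E,7S)-4-acetoxy-7-[(1R,5S)-1-acetoxy-5-[(2Z)-oct-2-en-1-yl]-2-oxocyclopent-3-en-1-yl]-7-[(tert-butoxycarbonyl)oxy]hept-5-enoate | O=C1C=C[C@H](C/C=C\CCCCC)[C@@]1(OC(C)=O)[C@@H](OC(=O)OC(C)(C)C)/C=C/[C@H](OC(C)=O)CCC(=O)OC | intermediate
19 | methyl (4R,5E)-4-acetoxy-6-[(1S,5S,6R)-1-acetoxy-5-[(2Z)-oct-2-en-1-yl]-2-oxobicyclo[3.1.0]hex-3-en-6-yl]hex-5-enoate (6-endo alkenyl) | O=C1C=C[C@@]2(C/C=C\CCCCC)[C@@H](/C=C/[C@H](OC(C)=O)CCC(=O)OC)[C@@]12OC(C)=O | intermediate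
20 | clavubicyclone, methyl (4R)-4-acetoxy-4-[(1S,4R,5R)-1-acetoxy-7-[(2Z)-oct-2-en-1-yl]-8-oxobicyclo[3.2.1]octa-2,6-dien-4-yl]butanoate | CCCCC/C=C\CC1=C[C@H]2C(=O)[C@]1(OC(C)=O)C=C[C@H]2[C@@H](CCC(=O)OC)OC(C)=O | target

**Totals**
Total step count: 7. Longest linear sequence: 5 (steps 1, 2, 3, 6, 7); the chain fragment joins after 2 steps (4, 5).
Stereocentres: C4 in step 4; C12 relay centre in step 1; C8 in step 6; C5 and C10 in step 7.

**Steps most likely to fail, with fallbacks**

Step 7 (closure/Cope cascade). The C12 dienolate can expel the C8 acetate (E1cB to a cyclopentadienone) before it alkylates, or close with the alkenyl group exo, which does not rearrange at a temperature the product tolerates (it can lose CO on heating). The fallback sets out from 18 and returns at 19, then 20. Compound 18 is treated with TBSOTf and Et3N in CH2Cl2 at −78 °C to give the neutral silyl dienol ether methyl (4R,5E,7S)-4-acetoxy-7-[(1R)-1-acetoxy-2-[(tert-butyldimethylsilyl)oxy]-5-[(2Z)-oct-2-en-1-yl]cyclopenta-2,4-dien-1-yl]-7-[(tert-butoxycarbonyl)oxy]hept-5-enoate F1, in which no carbanion is present to eject acetate. Catalytic TMSOTf at −78 → −20 °C then ionises the allylic carbonate, and the siloxydiene γ-carbon C12 closes on C7 in a vinylogous Mukaiyama-type alkylation; because the allyl cation is planar, both C7 epimers converge. Loss of silicon gives 19, which rearranges to 20 as before.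

Step 6 (aldol at the acetoxy-bearing carbon). The lithium aldolate may transfer the C8 acetyl group to the C7 oxygen or revert, and the C7 selectivity may be low. The fallback sets out from 8 and returns at 18. Compound 8 is silylated (TMSOTf, Et3N, CH2Cl2, 0 °C) to (5S)-5-[(2Z)-oct-2-en-1-yl]-2-(trimethylsilyloxy)cyclopenta-1,3-dien-1-yl acetate F2, which is used at once in a BF3·OEt2-mediated Mukaiyama aldol with 15 at −78 °C. This gives the free carbinol methyl (4R,5E,7S)-4-acetoxy-7-[(1R,5S)-1-acetoxy-5-[(2Z)-oct-2-en-1-yl]-2-oxocyclopent-3-en-1-yl]-7-hydroxyhept-5-enoate F3 without any alkoxide being formed. The C7 epimers are separated, and Boc2O with catalytic DMAP in MeCN at 0 °C converts F3 into 18.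

Step 3 (Mn(OAc)3 acetoxylation). Conversion may stall, the α′-keto radical may attack the chain alkene, or C12 may partly epimerise in hot acetic acid. The fallback sets out from 7 and returns at 8. Kinetic α′-deprotonation of 7 (LiHMDS, THF, −78 °C) and oxidation of the enolate with 2-(phenylsulfonyl)-3-phenyloxaziridine give (4S,5R)-5-hydroxy-4-[(2Z)-oct-2-en-1-yl]cyclopent-2-en-1-one F4. Acetylation (Ac2O, pyridine, cat. DMAP, 0 °C) then gives 8.

**Further compounds**
F1 | step 7 | methyl (4R,5E,7S)-4-acetoxy-7-[(1R)-1-acetoxy-2-[(tert-butyldimethylsilyl)oxy]-5-[(2Z)-oct-2-en-1-yl]cyclopenta-2,4-dien-1-yl]-7-[(tert-butoxycarbonyl)oxy]hept-5-enoate | CC(C)(C)[Si](C)(C)OC1=CC=C(C/C=C\CCCCC)[C@@]1(OC(C)=O)[C@@H](OC(=O)OC(C)(C)C)/C=C/[C@H](OC(C)=O)CCC(=O)OC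
F2 | step 6 | (5S)-5-[(2Z)-oct-2-en-1-yl]-2-(trimethylsilyloxy)cyclopenta-1,3-dien-1-yl acetate | C[Si](C)(C)OC1=C(OC(C)=O)[C@@H](C/C=C\CCCCC)C=C1
F3 | step 6 | methyl (4R,5E,7S)-4-acetoxy-7-[(1R,5S)-1-acetoxy-5-[(2Z)-oct-2-en-1-yl]-2-oxocyclopent-3-en-1-yl]-7-hydroxyhept-5-enoate | O=C1C=C[C@H](C/C=C\CCCCC)[C@@]1(OC(C)=O)[C@@H](O)/C=C/[C@H](OC(C)=O)CCC(=O)OC
F4 | step 3 | (4S,5R)-5-hydroxy-4-[(2Z)-oct-2-en-1-yl]cyclopent-2-en-1-one | O=C1C=C[C@H](C/C=C\CCCCC)[C@H]1O
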